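(Readings and results stem from a simulated flask on assumed constants; scatter was added.)

- Late in the two earlier runs, where substrate and coupling partner give target over a catalyst, the target stopped rising: zeta, at 62 °C, stood near 58.5% and beta, at 112 °C, near 53.7%, as readings, and I took one partner per target, so that the partner, charged below the substrate, was the limiting reagent and allowed 70.0%.

common to all: substrate 31 mM; coupling partner 21.7 mM
- zeta: catalyst 0.15 mM; temperature 62 °C; run made earlier
- beta: catalyst 0.24 mM; temperature 112 °C; run made earlier
- amber: catalyst 0.11 mM; temperature 130 °C; time 12 min
- ochre: catalyst 0.11 mM; temperature 40 °C; time 12 min
- red: catalyst 0.11 mM; temperature 70 °C; time 12 min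
- violet: catalyst 0.11 mM; temperature 100 °C; time 12 min

- zeta (time / min: target / %): 25.0: 29; 60.0: 49; 120: 59; 300: 58
- beta (time / min: target / %): 6.00: 51; 12.0: 56; 20.0: 52; 25.0: 53

(standard deviation of a reading: 2 percentage points)

* the best flask by amount of target, in percent of the substrate charged; "all alike" if 1.5 percentage points covers them all (amber / ochre / red / violet / all alike)
* amount of target at the end, in percent of the substrate charged, amber
* amount of target at the end, in percent of the substrate charged, ochre
* amount of target at the end, in percent of the substrate charged, red
* amount of target at the end, in percent of the substrate charged, violet



- So I took it that some partner had gone elsewhere, and I reckoned the waste ratio, partner lost per partner that reached target, as the gap to that ceiling over the plateau as read: 0.197 in zeta and 0.304 in beta.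
- I supposed that the loss ran without catalyst while the coupling ran with it, so that, with the substrate and partner charges held as they stood in these flasks, the ratio times the catalyst charge, 0.0295 mM in zeta and 0.0730 mM in beta, would depend on temperature and not on the catalyst charge; this product I called the waste dose.
- Between those two temperatures the dose, as read from scattered readings, grew by a factor of 2.48, and I let it go on at the same pace per degree, which gave 0.101 mM for amber.
- In the first instants of amber, hotter than beta, I pictured both paths drawing on a full partner charge, with about half of beta's catalyst behind the coupling.
- For the middle I had beta's reading of 51% at 6.00 min against its plateau near 53.7%, so I took amber, hotter but with less catalyst, to reach its own plateau inside its 12 min.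
- At the end amber's ratio of 0.920 left me a plateau of 36.4%.
- The forecast named amber as best, with amber 51%, ochre 4.5%, red 18% and violet 42%, and it read the late times thus: “The plateau is therefore slightly lower when hot”. My figure for amber stood below its own.
- The flasks gave amber as best, with amber 41.5%, ochre 1.38%, red 14.2% and violet 36.5%. Amber lay below the forecast and above my plateau, and left ten times as long it stood at 42.4%, at 120 min. Its own waste dose, reckoned from that late value, came to 0.0717 mM against my 0.101 mM.

    coupling partner + catalyst + intermediate → catalyst + target (k = 15000 M⁻² min⁻¹, Ea = 43.0 kJ mol⁻¹)
    2 coupling partner → homo dimer (k = 0.380 M⁻¹ min⁻¹, Ea = 60.0 kJ mol⁻¹)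
    substrate + catalyst → catalyst + intermediate (k = 1100 M⁻¹ min⁻¹, Ea = 45.0 kJ mol⁻¹)
    (constants at 70 °C)

- For the flask like ochre at 40 °C but with 0.44 mM of catalyst, the same pace gave a dose of 0.0198 mM and so a plateau of 67.0%. At 12.0 min that flask held 13.7% target with 78.2% of its partner charge left, which together make room for 68.5%, slightly above that plateau.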